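**Strategy.** The route rests on disconnecting C17–C18 and the C19–CH3 bond next to the anti C16/C17 dioxygen pair, the carbons that become the bromotetrahydrofuran ring (O16, C16–C19). In one operation, zirconium-catalysed methylalumination of a silyl-protected butynol (C18–C21) fixes the E C18=C19 geometry, and the resulting alkenylalanate adds to (R)-glyceraldehyde acetonide (C15–C17) with Felkin–Anh control of C17. The precursors are therefore a terminal alkyne and a chiral-pool aldehyde. 5-endo bromoetherification, chelation-controlled extension at C15, oxazole alkylation, ring-closing metathesis of the macrolactone and a late Z-selective Wittig reaction complete the target.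

Key step: step 2

Remark: atom numbers are those of the macrolide (C1 lactone carbonyl to C25 carboxyl); CIP letters are those of each compound as drawn and can change between intermediates where substituent priorities change although no bond at the stereocentre is broken.

Step 1
Reactants: 1 but-3-yn-1-ol
Product: 2 4-(triisopropylsilyloxy)but-1-yne
Conditions: TIPSCl, imidazole, CH2Cl2, 0 °C → rt
Reagents that add atoms: triisopropylsilyl chloride, CC(C)[Si](Cl)(C(C)C)C(C)C
Why: Routine silylation of a primary alcohol; the bulky silyl ether tolerates the aluminium reagents of step 2 and the acid of step 4.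

Step 2
Reactants: 2 4-(triisopropylsilyloxy)but-1-yne; 3 (R)-glyceraldehyde acetonide [(4R)-2,2-dimethyl-1,3-dioxolane-4-carbaldehyde]
Product: 6 (1S,2E)-1-[(4R)-2,2-dimethyl-1,3-dioxolan-4-yl]-3-methyl-5-(triisopropylsilyloxy)pent-2-en-1-ol, via E-alkenyldimethylalane 4 (not isolated), via lithium alkenylalanate 5 (not isolated)
Conditions: Me3Al, Cp2ZrCl2 (cat.), CH2Cl2, 0 °C → rt; excess Me3Al removed in vacuo; n-BuLi, hexane/THF, −78 °C; then 3, −78 → −40 °C
Reagents that add atoms: trimethylaluminium, C[Al](C)C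
Why: Zirconium-catalysed syn methylalumination (Negishi carboalumination) places CH3 on the internal carbon C19 and aluminium on the terminal carbon C18 of 2, so alane 4 has the E geometry that the later anti bromoetherification needs; once excess Me3Al is stripped off, n-BuLi turns 4 into the more nucleophilic alanate 5, which transfers its alkenyl group to the aldehyde carbon C17 of 3 with retention of alkene geometry. The closest known reaction type is the addition of carboalumination-derived alkenylalanates to aldehydes. No ring is closed. The new C17 stereocentre is controlled by the C16 dioxolane centre: in the Felkin–Anh arrangement the C16–O bond lies anti to the incoming nucleophile, which should give the 16,17-anti alcohol. The step needs regioselective carbometalation (secured by the terminal alkyne and the zirconium catalyst), alkenyl rather than alkyl transfer (secured by the preferred migration of the sp2 carbon from the alanate) and non-chelated facial selectivity (secured by the coordinatively saturated alanate and the poorly chelating acetonide oxygens).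

Step 3
Reactants: 6 allylic alcohol (16R,17S)
Product: 7 C17 4-methoxybenzyl (PMB) ether of 6 (16R,17S,18E)
Conditions: NaH, PMBCl, n-Bu4NI (cat.), THF/DMF, 0 °C → rt
Reagents that add atoms: 4-methoxybenzyl chloride, COc1ccc(CCl)cc1
Why: Williamson etherification of the secondary allylic alkoxide; the ether shields O17 through the halocyclisation and the basic steps and can later be removed oxidatively without forming an alkoxide next to the bromide.

Step 4
Reactants: 7 PMB ether acetonide
Product: 8 (2R,3S,4E)-3-(4-methoxybenzyloxy)-5-methyl-7-(triisopropylsilyloxy)hept-4-ene-1,2-diol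
Conditions: AcOH/H2O (4:1), rt
Reagents that add atoms: none
Why: Mild aqueous acid hydrolysis of a terminal isopropylidene acetal, under which the primary TIPS ether and the PMB ether should survive.

Step 5
Reactants: 8 C15,C16-diol
Product: 9 (2R,3S,4E)-2-hydroxy-3-(4-methoxybenzyloxy)-5-methyl-7-(triisopropylsilyloxy)hept-4-en-1-yl acetate
Conditions: AcCl, 2,4,6-collidine, CH2Cl2, −78 °C
Reagents that add atoms: acetyl chloride, CC(=O)Cl
Why: Selective acylation of the less hindered primary hydroxyl at low temperature; masking O15 leaves O16 as the only hydroxyl that can attack the alkene, which removes the competing six-membered ring closure.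

Step 6
Reactants: 9 O15 acetate with free O16–H
Product: 10 [(2R,3R,4S,5R)-4-bromo-3-(4-methoxybenzyloxy)-5-methyl-5-[2-(triisopropylsilyloxy)ethyl]oxolan-2-yl]methyl acetate (C15 substituent, Br and C19–CH3 on one face of the ring; O17 and the C20 chain on the other)
Conditions: NBS, CH2Cl2, −40 → 0 °C, dark
Reagents that add atoms: N-bromosuccinimide, O=C1CCC(=O)N1Br
Why: Electrophilic bromoetherification in the 5-endo mode: O16 opens the bromonium ion at the tertiary carbon C19 anti to bromine, so the E alkene gives Br cis to the C19 methyl, and 1,3-allylic strain between that methyl and the C17 substituents keeps H17 in the alkene plane with C16 and the PMB ether on opposite faces, which should set C18 (S) and C19 (R) with bromine trans to O17.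

Step 7
Reactants: 10 bromotetrahydrofuran acetate
Product: 11 [(2R,3R,4S,5R)-4-bromo-3-(4-methoxybenzyloxy)-5-methyl-5-[2-(triisopropylsilyloxy)ethyl]oxolan-2-yl]methanol
Conditions: K2CO3 (cat.), MeOH, 0 °C
Reagents that add atoms: none
Why: Base-catalysed transesterification removes the acetate; the bromide has no anti-periplanar hydrogen and O17 is etherified, so neither elimination nor epoxide formation is expected.

Step 8
Reactants: 11 primary alcohol
Product: 12 (2S,3R,4S,5R)-4-bromo-3-(4-methoxybenzyloxy)-5-methyl-5-[2-(triisopropylsilyloxy)ethyl]oxolane-2-carbaldehyde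
Conditions: TEMPO (cat.), PhI(OAc)2, CH2Cl2, rt
Reagents that add atoms: none
Why: Oxoammonium oxidation of a primary alcohol under non-basic conditions that should neither epimerise C16 nor eliminate the β-alkoxy group; the aldehyde is used crude.

Step 9
Reactants: 13 (S)-3-bromo-2-methylpropan-1-ol
Product: 14 (S)-(3-bromo-2-methylpropoxy)(tert-butyl)dimethylsilane
Conditions: TBSCl, imidazole, CH2Cl2, rt
Reagents that add atoms: tert-butyldimethylsilyl chloride, CC(C)(C)[Si](C)(C)Cl
Why: Routine silylation of a primary alcohol that leaves the C13 stereocentre untouched.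

Step 10
Reactants: 14 (S)-bromide; 12 aldehyde
Product: 16 (1S,3R)-1-[(2R,3R,4S,5R)-4-bromo-3-(4-methoxybenzyloxy)-5-methyl-5-[2-(triisopropylsilyloxy)ethyl]oxolan-2-yl]-4-(tert-butyldimethylsilyloxy)-3-methylbutan-1-ol, via Grignard reagent 15 (not isolated)
Conditions: 14, Mg, Et2O, reflux; then 12, MgBr2·OEt2, CH2Cl2, −78 °C
Reagents that add atoms: none
Why: Grignard addition under Cram-chelate control: magnesium bridges the aldehyde oxygen and the ring oxygen O16 and the nucleophile attacks C15 from the side of H16, which should give the 15,16-syn (15S) alcohol, while C13 arrives with the reagent.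

Step 11
Reactants: 16 C15 alcohol
Product: 17 O15-methyl ether of 16 (13R,15S,16R,17R,18S,19R)
Conditions: NaH, MeI, THF/DMF, 0 °C
Reagents that add atoms: iodomethane, CI
Why: Williamson methylation of the C15 alkoxide; it cannot displace the bromide because O15 sits on the same ring face as bromine.

Step 12
Reactants: 17 bis-silyl ether
Product: 18 (2R,4S)-4-[(2R,3R,4S,5R)-4-bromo-3-(4-methoxybenzyloxy)-5-methyl-5-[2-(triisopropylsilyloxy)ethyl]oxolan-2-yl]-4-methoxy-2-methylbutan-1-ol
Conditions: PPTS, MeOH, rt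
Reagents that add atoms: none
Why: Acid-catalysed methanolysis that should discriminate the primary TBS ether from the far more robust primary TIPS ether.

Step 13
Reactants: 18 C12 alcohol
Product: 19 (2R,3R,4S,5R)-4-bromo-2-[(1S,3R)-4-iodo-1-methoxy-3-methylbutyl]-3-(4-methoxybenzyloxy)-5-methyl-5-[2-(triisopropylsilyloxy)ethyl]oxolane
Conditions: I2, PPh3, imidazole, CH2Cl2, 0 °C → rt
Reagents that add atoms: iodine, II
Why: Appel-type iodination of a primary alcohol through its alkoxyphosphonium salt.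

Step 14
Reactants: 20 ethyl 2-methyl-1,3-oxazole-4-carboxylate
Product: 22 1-(2-methyl-1,3-oxazol-4-yl)ethan-1-one, via Weinreb amide 21 (not isolated)
Conditions: MeNH(OMe)·HCl, i-PrMgCl, THF, −20 °C; then MeMgBr, −20 → 0 °C
Reagents that add atoms: methylmagnesium bromide, C[Mg]Br
Why: One-pot ester to ketone conversion: the magnesium amide of N,O-dimethylhydroxylamine gives Weinreb amide 21, whose chelated tetrahedral adduct with MeMgBr stops at the ketone stage.

Step 15
Reactants: 22 methyl ketone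
Product: 23 (2E)-N-methoxy-N-methyl-3-(2-methyl-1,3-oxazol-4-yl)but-2-enamide
Conditions: (EtO)2P(O)CH2C(O)N(OMe)Me, NaH, THF, 0 °C → reflux
Reagents that add atoms: diethyl [2-(methoxy(methyl)amino)-2-oxoethyl]phosphonate, CCOP(=O)(CC(=O)N(C)OC)OCC
Why: Horner–Wadsworth–Emmons olefination of the methyl ketone with a stabilised phosphonate anion, which should favour the E isomer (oxazole trans to the amide), any Z isomer being removable by chromatography.

Step 16
Reactants: 23 unsaturated Weinreb amide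
Product: 24 (2E)-3-(2-methyl-1,3-oxazol-4-yl)but-2-enal
Conditions: i-Bu2AlH, THF, −78 °C
Reagents that add atoms: none
Why: Partial reduction of a Weinreb amide, whose aluminium chelate collapses to the aldehyde only on work-up, so over-reduction is avoided.

Step 17
Reactants: 24 enal
Product: 26 (2E,4R,5S)-5-methyl-2-(2-methyl-1,3-oxazol-4-yl)hepta-2,6-dien-4-ol (target numbering 4S,5R), via diisopinocampheylborinate 25 (not isolated)
Conditions: cis-2-butene, KOt-Bu, n-BuLi, THF, −78 → −45 °C; (+)-Ipc2BOMe [(−)-α-pinene series], −78 °C; BF3·OEt2; 24, −78 °C; NaOH, H2O2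
Reagents that add atoms: cis-2-butene, C/C=C\C
Why: Asymmetric crotylboration: the chair transition state converts the Z crotyl geometry into the 4,5-syn relationship and the isopinocampheyl groups of the (−)-α-pinene series select the aldehyde face that should give (4S,5R) in target numbering.

Step 18
Reactants: 26 homoallylic alcohol
Product: 27 4-[(2E,4R,5S)-4-(tert-butyldimethylsilyloxy)-5-methylhepta-2,6-dien-2-yl]-2-methyl-1,3-oxazole
Conditions: TBSOTf, 2,6-lutidine, CH2Cl2, −78 → 0 °C
Reagents that add atoms: tert-butyldimethylsilyl trifluoromethanesulfonate, CC(C)(C)[Si](C)(C)OS(=O)(=O)C(F)(F)F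
Why: Silylation of a hindered secondary allylic alcohol with the reactive silyl triflate.

Step 19
Reactants: 27 2-methyloxazole; 19 primary iodide
Product: 29 2-[(3S,5S)-5-{(2R,3R,4S,5R)-4-bromo-3-(4-methoxybenzyloxy)-5-methyl-5-[2-(triisopropylsilyloxy)ethyl]oxolan-2-yl}-5-methoxy-3-methylpentyl]-4-[(2E,4R,5S)-4-(tert-butyldimethylsilyloxy)-5-methylhepta-2,6-dien-2-yl]-1,3-oxazole, via 2-(lithiomethyl)oxazole 28 (not isolated)
Conditions: 27, LiNEt2 (from Et2NH, n-BuLi), THF, −78 °C; then 19, −78 → −20 °C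
Reagents that add atoms: none
Why: Lateral lithiation of the 2-methyloxazole, in which lithium diethylamide equilibrates any ring-lithiated species to the 2-(lithiomethyl)oxazole, followed by SN2 alkylation with the primary iodide forms C11–C12; the secondary bromide is flanked by a quaternary carbon and lacks an anti hydrogen, so it should be spared.

Step 20
Reactants: 29 PMB ether
Product: 30 (2S,3R,4S,5R)-4-bromo-2-[(1S,3S)-5-{4-[(2E,4R,5S)-4-(tert-butyldimethylsilyloxy)-5-methylhepta-2,6-dien-2-yl]-1,3-oxazol-2-yl}-1-methoxy-3-methylpentyl]-5-methyl-5-[2-(triisopropylsilyloxy)ethyl]oxolan-3-ol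
Conditions: DDQ, CH2Cl2/pH 7 buffer, 0 °C
Reagents that add atoms: none
Why: Oxidative cleavage of the PMB ether through its benzylic oxocarbenium ion under buffered conditions frees O17 without forming an alkoxide trans to the bromide.

Step 21
Reactants: 30 C17 alcohol
Product: 31 O17 acrylate (prop-2-enoate) of 30
Conditions: acryloyl chloride, i-Pr2NEt, CH2Cl2, −20 → 0 °C
Reagents that add atoms: acryloyl chloride, C=CC(=O)Cl
Why: Acylation of the secondary alcohol with an acid chloride and a hindered amine base that is too weak to close an epoxide from the trans-bromohydrin.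

Step 22
Reactants: 31 acrylate with C3 vinyl group
Product: 32 O5-TBS, O21-TIPS macrolactone (2E,4S,5R,6E,13S,15S,16R,17R,18S,19R), i.e. the C1–C21 ring system of the target with C21 as CH2OTIPS
Conditions: second-generation Grubbs catalyst (cat.), toluene, 80 °C, high dilution
Reagents that add atoms: none
Why: Ring-closing metathesis between the acrylate and the C3 vinyl group closes the macrolactone; the conjugated trisubstituted C6=C7 alkene should be inert and the E enoate is the thermodynamically preferred product.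

Step 23
Reactants: 32 bis-silyl macrolactone
Product: 33 C5,C21-diol macrolactone
Conditions: HF·pyridine, pyridine, THF, 0 °C → rt
Reagents that add atoms: none
Why: Buffered fluoride cleaves both silyl ethers without a basic medium that could open the lactone.

Step 24
Reactants: 33 diol
Product: 34 C21 aldehyde with free C5 hydroxyl
Conditions: TEMPO (cat.), PhI(OAc)2, CH2Cl2, rt
Reagents that add atoms: none
Why: The oxoammonium oxidation distinguishes the unhindered primary C21 alcohol from the hindered secondary allylic C5 alcohol, so only the aldehyde should form.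

Step 25
Reactants: 35 (S)-citramalic acid
Product: 36 [(4S)-2,2,4-trimethyl-5-oxo-1,3-dioxolan-4-yl]acetic acid
Conditions: Me2C(OMe)2, TsOH (cat.), rt
Reagents that add atoms: 2,2-dimethoxypropane, COC(C)(C)OC
Why: Acid-catalysed ketal exchange ties the tertiary hydroxyl and the adjacent carboxyl into a five-membered dioxolanone and leaves the distal carboxyl free; the stereocentre is not involved.

Step 26
Reactants: 36 dioxolanone acid
Product: 37 (5S)-5-(2-hydroxyethyl)-2,2,5-trimethyl-1,3-dioxolan-4-one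
Conditions: BH3·THF, THF, 0 °C → rt
Reagents that add atoms: none
Why: Borane reduces the free carboxylic acid through its acyloxyborane much faster than the dioxolanone ester.

Step 27
Reactants: 37 primary alcohol
Product: 38 (5S)-5-(2-iodoethyl)-2,2,5-trimethyl-1,3-dioxolan-4-one
Conditions: I2, PPh3, imidazole, CH2Cl2, 0 °C
Reagents that add atoms: iodine, II
Why: Appel-type iodination of a primary alcohol under near-neutral conditions that the dioxolanone tolerates.

Step 28
Reactants: 38 primary iodide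
Product: 39 triphenyl{2-[(4S)-2,2,4-trimethyl-5-oxo-1,3-dioxolan-4-yl]ethyl}phosphonium iodide
Conditions: PPh3, MeCN, 80 °C
Reagents that add atoms: triphenylphosphine, c1ccc(cc1)P(c1ccccc1)c1ccccc1
Why: SN2 quaternisation of triphenylphosphine by the primary iodide.

Step 29
Reactants: 39 phosphonium iodide; 34 C21 aldehyde
Product: 41 target protected as the C24/C25 acetonide (2,2-dimethyl-1,3-dioxolan-4-one), 21Z, via phosphonium ylide 40 (not isolated)
Conditions: 39, NaN(SiMe3)2, THF, −78 °C; then 34, −78 → 0 °C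
Reagents that add atoms: none
Why: Wittig olefination with a non-stabilised ylide under lithium-free conditions passes through the kinetically favoured cis-oxaphosphetane and should give the Z C21=C22 alkene, the ylide adding to the aldehyde at low temperature faster than it enolises it or attacks the lactone.

Step 30
Reactants: 41 dioxolanone-protected macrolide
Product: 42 CNP0163177.2 (2E,4S,5R,6E,13S,15S,16R,17R,18S,19R,21Z,24S)
Conditions: AcOH/THF/H2O (3:1:1), 40 °C
Reagents that add atoms: none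
Why: Mild aqueous acid hydrolyses the acyloxy ketal at its ketal carbon, releasing the tertiary alcohol and the carboxylic acid with loss of acetone under conditions that the allylic alcohol, the lactone and the bromide should tolerate.

**Compound list**

1 | but-3-yn-1-ol | C#CCCO | starting material
2 | 4-(triisopropylsilyloxy)but-1-yne | C#CCCO[Si](C(C)C)(C(C)C)C(C)C | intermediate
3 | (R)-glyceraldehyde acetonide | O=C[C@H]1COC(C)(C)O1 | starting material
4 | dimethyl[(1E)-2-methyl-4-(triisopropylsilyloxy)but-1-en-1-yl]alane | C[Al](C)/C=C(\C)CCO[Si](C(C)C)(C(C)C)C(C)C | intermediate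
5 | lithium butyl(dimethyl)[(1E)-2-methyl-4-(triisopropylsilyloxy)but-1-en-1-yl]aluminate | [Li+].CCCC[Al-](C)(C)/C=C(\C)CCO[Si](C(C)C)(C(C)C)C(C)C | intermediate
6 | (1S,2E)-1-[(4R)-2,2-dimethyl-1,3-dioxolan-4-yl]-3-methyl-5-(triisopropylsilyloxy)pent-2-en-1-ol | O[C@@H](/C=C(\C)CCO[Si](C(C)C)(C(C)C)C(C)C)[C@H]1COC(C)(C)O1 | intermediate
7 | C17 PMB ether of 6 | COc1ccc(CO[C@@H](/C=C(\C)CCO[Si](C(C)C)(C(C)C)C(C)C)[C@H]2COC(C)(C)O2)cc1 | intermediate
8 | (2R,3S,4E)-3-(4-methoxybenzyloxy)-5-methyl-7-(triisopropylsilyloxy)hept-4-ene-1,2-diol | COc1ccc(CO[C@@H](/C=C(\C)CCO[Si](C(C)C)(C(C)C)C(C)C)[C@H](O)CO)cc1 | intermediate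
9 | (2R,3S,4E)-2-hydroxy-3-(4-methoxybenzyloxy)-5-methyl-7-(triisopropylsilyloxy)hept-4-en-1-yl acetate | COc1ccc(CO[C@@H](/C=C(\C)CCO[Si](C(C)C)(C(C)C)C(C)C)[C@H](O)COC(C)=O)cc1 | intermediate
10 | [(2R,3R,4S,5R)-4-bromo-3-(4-methoxybenzyloxy)-5-methyl-5-[2-(triisopropylsilyloxy)ethyl]oxolan-2-yl]methyl acetate | CC(=O)OC[C@H]1O[C@](C)(CCO[Si](C(C)C)(C(C)C)C(C)C)[C@@H](Br)[C@@H]1OCc1ccc(OC)cc1 | intermediate
11 | [(2R,3R,4S,5R)-4-bromo-3-(4-methoxybenzyloxy)-5-methyl-5-[2-(triisopropylsilyloxy)ethyl]oxolan-2-yl]methanol | OC[C@H]1O[C@](C)(CCO[Si](C(C)C)(C(C)C)C(C)C)[C@@H](Br)[C@@H]1OCc1ccc(OC)cc1 | intermediate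
12 | (2S,3R,4S,5R)-4-bromo-3-(4-methoxybenzyloxy)-5-methyl-5-[2-(triisopropylsilyloxy)ethyl]oxolane-2-carbaldehyde | O=C[C@H]1O[C@](C)(CCO[Si](C(C)C)(C(C)C)C(C)C)[C@@H](Br)[C@@H]1OCc1ccc(OC)cc1 | intermediate
13 | (S)-3-bromo-2-methylpropan-1-ol | BrC[C@@H](C)CO | starting material
14 | (S)-(3-bromo-2-methylpropoxy)(tert-butyl)dimethylsilane | BrC[C@@H](C)CO[Si](C)(C)C(C)(C)C | intermediate
15 | [(2S)-3-(tert-butyldimethylsilyloxy)-2-methylpropyl]magnesium bromide | Br[Mg]C[C@@H](C)CO[Si](C)(C)C(C)(C)C | intermediate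
16 | (1S,3R)-1-[(2R,3R,4S,5R)-4-bromo-3-(4-methoxybenzyloxy)-5-methyl-5-[2-(triisopropylsilyloxy)ethyl]oxolan-2-yl]-4-(tert-butyldimethylsilyloxy)-3-methylbutan-1-ol | CC(C)(C)[Si](C)(C)OC[C@H](C)C[C@H](O)[C@H]1O[C@](C)(CCO[Si](C(C)C)(C(C)C)C(C)C)[C@@H](Br)[C@@H]1OCc1ccc(OC)cc1 | intermediate
17 | O15-methyl ether of 16 | CC(C)(C)[Si](C)(C)OC[C@H](C)C[C@H](OC)[C@H]1O[C@](C)(CCO[Si](C(C)C)(C(C)C)C(C)C)[C@@H](Br)[C@@H]1OCc1ccc(OC)cc1 | intermediate
18 | (2R,4S)-4-[(2R,3R,4S,5R)-4-bromo-3-(4-methoxybenzyloxy)-5-methyl-5-[2-(triisopropylsilyloxy)ethyl]oxolan-2-yl]-4-methoxy-2-methylbutan-1-ol | OC[C@H](C)C[C@H](OC)[C@H]1O[C@](C)(CCO[Si](C(C)C)(C(C)C)C(C)C)[C@@H](Br)[C@@H]1OCc1ccc(OC)cc1 | intermediate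
19 | (2R,3R,4S,5R)-4-bromo-2-[(1S,3R)-4-iodo-1-methoxy-3-methylbutyl]-3-(4-methoxybenzyloxy)-5-methyl-5-[2-(triisopropylsilyloxy)ethyl]oxolane | IC[C@H](C)C[C@H](OC)[C@H]1O[C@](C)(CCO[Si](C(C)C)(C(C)C)C(C)C)[C@@H](Br)[C@@H]1OCc1ccc(OC)cc1 | intermediate
20 | ethyl 2-methyl-1,3-oxazole-4-carboxylate | CCOC(=O)c1coc(C)n1 | starting material
21 | N-methoxy-N,2-dimethyl-1,3-oxazole-4-carboxamide | CON(C)C(=O)c1coc(C)n1 | intermediate
22 | 1-(2-methyl-1,3-oxazol-4-yl)ethan-1-one | CC(=O)c1coc(C)n1 | intermediate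
23 | (2E)-N-methoxy-N-methyl-3-(2-methyl-1,3-oxazol-4-yl)but-2-enamide | CON(C)C(=O)/C=C(\C)c1coc(C)n1 | intermediate
24 | (2E)-3-(2-methyl-1,3-oxazol-4-yl)but-2-enal | O=C/C=C(\C)c1coc(C)n1 | intermediate
25 | diisopinocampheylborinate of 26 | Cc1nc(/C(C)=C/[C@H](OB([C@H]2C[C@H]3C[C@@H]([C@@H]2C)C3(C)C)[C@H]2C[C@H]3C[C@@H]([C@@H]2C)C3(C)C)[C@@H](C)C=C)co1 | intermediate
26 | (2E,4R,5S)-5-methyl-2-(2-methyl-1,3-oxazol-4-yl)hepta-2,6-dien-4-ol | Cc1nc(/C(C)=C/[C@H](O)[C@@H](C)C=C)co1 | intermediate
27 | 4-[(2E,4R,5S)-4-(tert-butyldimethylsilyloxy)-5-methylhepta-2,6-dien-2-yl]-2-methyl-1,3-oxazole | Cc1nc(/C(C)=C/[C@H](O[Si](C)(C)C(C)(C)C)[C@@H](C)C=C)co1 | intermediate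
28 | 2-(lithiomethyl) derivative of 27 | [Li]Cc1nc(/C(C)=C/[C@H](O[Si](C)(C)C(C)(C)C)[C@@H](C)C=C)co1 | intermediate
29 | C3–C21 chain: O5-TBS, O15-methyl, O17-PMB, O21-TIPS (4S,5R,6E,13S,15S,16R,17R,18S,19R) | C(Cc1nc(/C(C)=C/[C@H](O[Si](C)(C)C(C)(C)C)[C@@H](C)C=C)co1)[C@H](C)C[C@H](OC)[C@H]2O[C@](C)(CCO[Si](C(C)C)(C(C)C)C(C)C)[C@@H](Br)[C@@H]2OCc2ccc(OC)cc2 | intermediate
30 | C17 alcohol from 29 (oxolan-3-ol; C16 now labelled S) | C(Cc1nc(/C(C)=C/[C@H](O[Si](C)(C)C(C)(C)C)[C@@H](C)C=C)co1)[C@H](C)C[C@H](OC)[C@H]2O[C@](C)(CCO[Si](C(C)C)(C(C)C)C(C)C)[C@@H](Br)[C@@H]2O | intermediate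
31 | O17 acrylate of 30 | C(Cc1nc(/C(C)=C/[C@H](O[Si](C)(C)C(C)(C)C)[C@@H](C)C=C)co1)[C@H](C)C[C@H](OC)[C@H]2O[C@](C)(CCO[Si](C(C)C)(C(C)C)C(C)C)[C@@H](Br)[C@@H]2OC(=O)C=C | intermediate
32 | O5-TBS, O21-TIPS macrolactone (2E,4S,5R,6E,13S,15S,16R,17R,18S,19R) | CO[C@H]1C[C@@H](C)CCc2nc(co2)/C(C)=C/[C@H](O[Si](C)(C)C(C)(C)C)[C@@H](C)/C=C/C(=O)O[C@@H]2[C@@H]1O[C@](C)(CCO[Si](C(C)C)(C(C)C)C(C)C)[C@H]2Br | intermediate
33 | C5,C21-diol macrolactone | CO[C@H]1C[C@@H](C)CCc2nc(co2)/C(C)=C/[C@H](O)[C@@H](C)/C=C/C(=O)O[C@@H]2[C@@H]1O[C@](C)(CCO)[C@H]2Br | intermediate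
34 | C21 aldehyde macrolactone | CO[C@H]1C[C@@H](C)CCc2nc(co2)/C(C)=C/[C@H](O)[C@@H](C)/C=C/C(=O)O[C@@H]2[C@@H]1O[C@](C)(CC=O)[C@H]2Br | intermediate
35 | (S)-citramalic acid | C[C@](O)(CC(=O)O)C(=O)O | starting material
36 | [(4S)-2,2,4-trimethyl-5-oxo-1,3-dioxolan-4-yl]acetic acid | C[C@]1(CC(=O)O)C(=O)OC(C)(C)O1 | intermediate
37 | (5S)-5-(2-hydroxyethyl)-2,2,5-trimethyl-1,3-dioxolan-4-one | C[C@]1(CCO)C(=O)OC(C)(C)O1 | intermediate
38 | (5S)-5-(2-iodoethyl)-2,2,5-trimethyl-1,3-dioxolan-4-one | C[C@]1(CCI)C(=O)OC(C)(C)O1 | intermediate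
39 | triphenyl{2-[(4S)-2,2,4-trimethyl-5-oxo-1,3-dioxolan-4-yl]ethyl}phosphonium iodide | C[C@]1(CC[P+](c2ccccc2)(c2ccccc2)c2ccccc2)C(=O)OC(C)(C)O1.[I-] | intermediate
40 | ylide of 39 | C[C@]1(CC=P(c2ccccc2)(c2ccccc2)c2ccccc2)C(=O)OC(C)(C)O1 | intermediate
41 | target with C24–OH and C25 carboxyl as the dioxolanone acetonide (21Z,24S) | CO[C@H]1C[C@@H](C)CCc2nc(co2)/C(C)=C/[C@H](O)[C@@H](C)/C=C/C(=O)O[C@@H]2[C@@H]1O[C@](C)(C/C=C\C[C@@]3(C)C(=O)OC(C)(C)O3)[C@H]2Br | intermediate
42 | CNP0163177.2 | CO[C@H]1C[C@@H](C)CCc2nc(co2)/C(C)=C/[C@H](O)[C@@H](C)/C=C/C(=O)O[C@@H]2[C@@H]1O[C@](C)(C/C=C\C[C@](C)(O)C(=O)O)[C@H]2Br | target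

**Step count and risk**

Total: 30 steps. Longest linear sequence: 20 steps from but-3-yn-1-ol (steps 1–8, 10–13, 19–24, 29, 30).

Steps most likely to fail:

Step 19. Substitution at the β-branched primary iodide may be slow, so that proton transfer and elimination by the basic lithiated oxazole consume a late intermediate. The fallback makes the C11–C12 bond first on simple partners and the C14–C15 bond last. It sets out from 27: its lithio derivative 28 is alkylated at the bromide end of commercial (R)-1-bromo-3-chloro-2-methylpropane (used in excess) to give 2-[(3S)-4-chloro-3-methylbutyl]-4-[(2E,4R,5S)-4-(tert-butyldimethylsilyloxy)-5-methylhepta-2,6-dien-2-yl]-1,3-oxazole F1. Magnesium insertion (activated Mg, THF, reflux) should give the C14 chloromagnesium reagent F2, which is added to aldehyde 12 in the presence of MgBr2·OEt2 as in step 10 to give the 15S alcohol F3. NaH/MeI methylation then returns to the route at 29.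

Step 22. At the dilution needed for ring closure, oligomerisation and slow turnover at the hindered C3 vinyl group may outrun cyclisation. The fallback moves metathesis to an intermolecular, concentrated setting and closes the ring by acylation. It sets out from 29: cross-metathesis with excess acrylic acid (second-generation Grubbs catalyst, CH2Cl2, 40 °C) should give the (2E)-enoic acid F4. DDQ removal of the PMB group gives the seco acid F5. Yamaguchi macrolactonisation (2,4,6-trichlorobenzoyl chloride, Et3N, then DMAP, toluene, high dilution) returns to the route at 32.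

Step 2. Facial discrimination at the aldehyde may be insufficient, leaving the 16,17-syn epimer mixed with 6. The fallback sets C17 by reduction instead of by C–C bond formation. It sets out from 6 as the epimer mixture: MnO2 oxidation of the allylic alcohol gives (2E)-1-[(4R)-2,2-dimethyl-1,3-dioxolan-4-yl]-3-methyl-5-(triisopropylsilyloxy)pent-2-en-1-one F6. Chelation-controlled 1,2-reduction with Zn(BH4)2 (Et2O, −30 °C) delivers hydride from the side of H16 of the zinc chelate between the carbonyl oxygen and O16, which should return the anti alcohol 6.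

**Further compounds**

F1 | step 19 | 2-[(3S)-4-chloro-3-methylbutyl]-4-[(2E,4R,5S)-4-(tert-butyldimethylsilyloxy)-5-methylhepta-2,6-dien-2-yl]-1,3-oxazole | C(Cc1nc(/C(C)=C/[C@H](O[Si](C)(C)C(C)(C)C)[C@@H](C)C=C)co1)[C@H](C)CCl
F2 | step 19 | chloromagnesium (Grignard) reagent from F1 | C(Cc1nc(/C(C)=C/[C@H](O[Si](C)(C)C(C)(C)C)[C@@H](C)C=C)co1)[C@H](C)C[Mg]Cl
F3 | step 19 | C15 alcohol (O15-desmethyl 29) | C(Cc1nc(/C(C)=C/[C@H](O[Si](C)(C)C(C)(C)C)[C@@H](C)C=C)co1)[C@H](C)C[C@H](O)[C@H]2O[C@](C)(CCO[Si](C(C)C)(C(C)C)C(C)C)[C@@H](Br)[C@@H]2OCc2ccc(OC)cc2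
F4 | step 22 | (2E)-enoic acid from 29 (C1 carboxylic acid, O17-PMB) | C(Cc1nc(/C(C)=C/[C@H](O[Si](C)(C)C(C)(C)C)[C@@H](C)/C=C/C(=O)O)co1)[C@H](C)C[C@H](OC)[C@H]2O[C@](C)(CCO[Si](C(C)C)(C(C)C)C(C)C)[C@@H](Br)[C@@H]2OCc2ccc(OC)cc2
F5 | step 22 | seco acid (C1 carboxylic acid, free C17 hydroxyl) | C(Cc1nc(/C(C)=C/[C@H](O[Si](C)(C)C(C)(C)C)[C@@H](C)/C=C/C(=O)O)co1)[C@H](C)C[C@H](OC)[C@H]2O[C@](C)(CCO[Si](C(C)C)(C(C)C)C(C)C)[C@@H](Br)[C@@H]2O
F6 | step 2 | (2E)-1-[(4R)-2,2-dimethyl-1,3-dioxolan-4-yl]-3-methyl-5-(triisopropylsilyloxy)pent-2-en-1-one | O=C(/C=C(\C)CCO[Si](C(C)C)(C(C)C)C(C)C)[C@H]1COC(C)(C)O1
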